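**Strategy.** The 3-hydroxy-2,2-dimethyl-6-methylidenecyclohexyl ring is cut as a [3+3] union across its CH2–CH2 bond (ring C4–C5) and its CMe2–CH bond (ring C2–C1). The key step exploits two 1,3-relationships: C5 and C1 both flank the exo-methylene carbon C6 (carried as a ketone), and C4 and C2 both flank the carbinol C3. An acetoacetate dianion is γ-alkylated by a Sharpless-derived epoxy tosylate; SnCl4 then makes the enol open the epoxide at its tertiary carbon and the product lactonises, fixing both ring stereocentres. Methylenation, hydroxyl-directed inversion of the carbinol and copper-catalysed coupling with an (S)-chroman allylic bromide (asymmetric allylic etherification, Suzuki ring closure) complete the target.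

Key step: step 2

Assumption: with the (E)-carbonate 21 the (S,S)-DACH-phenyl Trost ligand is taken to give the (S)-ether 22; if the sense of induction is the opposite, the (R,R)-ligand is used.

Step 1
Reactants: 1 3-methylbut-2-en-1-ol
Product: 3 [(2S)-3,3-dimethyloxiran-2-yl]methyl 4-methylbenzenesulfonate, via epoxy alcohol 2 (not isolated)
Conditions: Ti(OiPr)4 (5 mol %), L-(+)-diethyl tartrate (6 mol %), t-BuOOH, 4 Å MS, CH2Cl2, −20 °C; then TsCl, Et3N, DMAP (cat.), −10 °C
Reagents that add atoms: tert-butyl hydroperoxide CC(C)(C)OO; 4-toluenesulfonyl chloride Cc1ccc(cc1)S(=O)(=O)Cl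
Why: Sharpless asymmetric epoxidation with the L-(+)-tartrate catalyst should give the (2S)-epoxy alcohol (same facial sense as geraniol to (2S,3S)-epoxygeraniol), and in situ sulfonylation traps the water-soluble product without touching the stereocentre.

Step 2
Reactants: 3 [(2S)-3,3-dimethyloxiran-2-yl]methyl 4-methylbenzenesulfonate; 4 methyl 3-oxobutanoate
Product: 8 (1S,5S)-8,8-dimethyl-6-oxabicyclo[3.2.1]octane-2,7-dione, via acetoacetate dianion 5 (not isolated), via epoxy keto ester 6 (not isolated), via hydroxy keto ester 7 (not isolated)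
Conditions: 4, NaH, THF, 0 °C; n-BuLi, 0 °C; 3, −78 → 0 °C; AcOH (1 equiv), solvent exchange to CH2Cl2 in the same flask; SnCl4 (2.5 equiv), −78 → 23 °C
Reagents that add atoms: none
Why: The dianion is alkylated at its γ-carbon by SN2 displacement of the primary tosylate (ring CH2–CH2 bond); SnCl4 then chelates the β-keto ester as its enol and activates the epoxide, whose tertiary carbon is attacked by the enol α-carbon with inversion (CMe2–CH bond). The closest known reaction types are the γ-alkylation of 1,3-dicarbonyl dianions and the Lewis-acid epoxide cyclisation terminated by a β-keto ester enol. The carbocycle closes in a 6-(enolendo)-endo-tet mode and the γ-lactone by 5-exo-trig acyl transfer from the tin alkoxide to the ester, with loss of methanol. The carbinol stereocentre is that of the Sharpless epoxide (its C–O bond is never broken), while the ester-bearing carbon epimerises through the enol and only the epimer with the ester cis to the alkoxide can lactonise, so both epimers should drain into the cis-bridged lactone, whose bridgehead can no longer enolise. The step needs γ- over α-alkylation (secured by the dianion), attack at C–OTs rather than at the hindered epoxide, and C- over O-cyclisation or hydride shift; O-alkylation is reversible under SnCl4, which should funnel material to the C-alkylated product.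

Step 3
Reactants: 8 (1S,5S)-8,8-dimethyl-6-oxabicyclo[3.2.1]octane-2,7-dione
Product: 9 (1R,5S)-8,8-dimethyl-2-methylidene-6-oxabicyclo[3.2.1]octan-7-one (karahana lactone)
Conditions: Ph3PCH3Br, KOt-Bu, THF, 0 °C; then 8, 0 → 23 °C
Reagents that add atoms: methyltriphenylphosphonium bromide C[P+](c1ccccc1)(c1ccccc1)c1ccccc1.[Br-]
Why: Wittig methylenation should take the ketone in preference to the lactone, and the bridgehead α-carbon cannot enolise (Bredt's rule), so its configuration is safe from the basic ylide.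

Step 4
Reactants: 9 (1R,5S)-8,8-dimethyl-2-methylidene-6-oxabicyclo[3.2.1]octan-7-one
Product: 10 (1S,3R)-3-(hydroxymethyl)-2,2-dimethyl-4-methylidenecyclohexan-1-ol
Conditions: LiAlH4, THF, 0 °C
Reagents that add atoms: none
Why: Hydride reduction of the lactone should give the cis-diol without touching the 1,1-disubstituted alkene or either stereocentre.

Step 5
Reactants: 10 (1S,3R)-3-(hydroxymethyl)-2,2-dimethyl-4-methylidenecyclohexan-1-ol
Product: 11 (1S,3R)-3-({[tert-butyl(dimethyl)silyl]oxy}methyl)-2,2-dimethyl-4-methylidenecyclohexan-1-ol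
Conditions: TBSCl (1.05 equiv), imidazole, CH2Cl2, 0 °C
Reagents that add atoms: tert-butyldimethylsilyl chloride CC(C)(C)[Si](C)(C)Cl
Why: Silylation should be kinetically selective for the unhindered primary hydroxyl over the neopentylic secondary one.

Step 6
Reactants: 11 (1S,3R)-3-({[tert-butyl(dimethyl)silyl]oxy}methyl)-2,2-dimethyl-4-methylidenecyclohexan-1-ol
Product: 12 (3R)-3-({[tert-butyl(dimethyl)silyl]oxy}methyl)-2,2-dimethyl-4-methylidenecyclohexan-1-one
Conditions: Dess–Martin periodinane, NaHCO3, CH2Cl2, 23 °C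
Reagents that add atoms: none
Why: Dess–Martin oxidation removes the relay carbinol stereocentre, while the remaining stereocentre is separated from the new ketone by the quaternary carbon and cannot epimerise.

Step 7
Reactants: 12 (3R)-3-({[tert-butyl(dimethyl)silyl]oxy}methyl)-2,2-dimethyl-4-methylidenecyclohexan-1-one
Product: 13 (3R)-3-(hydroxymethyl)-2,2-dimethyl-4-methylidenecyclohexan-1-one
Conditions: Bu4NF, THF, 0 °C
Reagents that add atoms: none
Why: Fluoride cleaves the primary silyl ether and frees the hydroxyl needed as directing group.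

Step 8
Reactants: 13 (3R)-3-(hydroxymethyl)-2,2-dimethyl-4-methylidenecyclohexan-1-one
Product: 14 (1R,3R)-3-(hydroxymethyl)-2,2-dimethyl-4-methylidenecyclohexan-1-ol
Conditions: Me4NBH(OAc)3, AcOH/MeCN (1:1), −20 → 0 °C
Reagents that add atoms: none
Why: In this Evans–Saksena hydroxyl-directed reduction the primary hydroxyl exchanges onto boron and hydride is delivered intramolecularly to the ketone face syn to the hydroxymethyl arm (which sits 1,3 to the carbonyl when axial), so the new hydroxyl should end trans to that arm, while the free reagent does not reduce ketones and the cis-selective intermolecular path is suppressed.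

Step 9
Reactants: 14 (1R,3R)-3-(hydroxymethyl)-2,2-dimethyl-4-methylidenecyclohexan-1-ol
Product: 15 (1R,3R)-3-(iodomethyl)-2,2-dimethyl-4-methylidenecyclohexan-1-ol
Conditions: I2, PPh3, imidazole, toluene/MeCN, 0 → 40 °C
Reagents that add atoms: iodine II
Why: Appel-type iodination (SN2 on the alkoxyphosphonium ion) should occur only at the primary hydroxyl, the neopentylic secondary alcohol being inert and, being trans, unable to cyclise onto the iodide.

Step 10
Reactants: 15 (1R,3R)-3-(iodomethyl)-2,2-dimethyl-4-methylidenecyclohexan-1-ol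
Product: 16 tert-butyl{[(1R,3R)-3-(iodomethyl)-2,2-dimethyl-4-methylidenecyclohexyl]oxy}dimethylsilane
Conditions: TBSOTf, 2,6-lutidine, CH2Cl2, −78 → 0 °C
Reagents that add atoms: tert-butyldimethylsilyl trifluoromethanesulfonate CC(C)(C)[Si](C)(C)OS(=O)(=O)C(F)(F)F
Why: The silyl triflate protects the hindered secondary alcohol so that the iodide can be metallated.

Step 11
Reactants: 17 2-methylbenzene-1,4-diol
Product: 18 2-methyl-4-{[tri(propan-2-yl)silyl]oxy}phenol
Conditions: TIPSCl (1.0 equiv), imidazole, DMF, 0 °C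
Reagents that add atoms: triisopropylsilyl chloride CC(C)[Si](Cl)(C(C)C)C(C)C
Why: The bulky silyl chloride should react faster at the hydroxyl flanked by two ring hydrogens than at the one ortho to the methyl group.

Step 12
Reactants: 18 2-methyl-4-{[tri(propan-2-yl)silyl]oxy}phenol
Product: 19 2-bromo-6-methyl-4-{[tri(propan-2-yl)silyl]oxy}phenol
Conditions: NBS, i-Pr2NH (cat.), CH2Cl2, 0 °C
Reagents that add atoms: N-bromosuccinimide BrN1C(=O)CCC1=O
Why: Amine-catalysed electrophilic bromination is directed ortho to the free phenol, whose para position is blocked and whose other ortho position carries the methyl group.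

Step 13
Reactants: 20 (2E)-3,7-dimethylocta-2,6-dien-1-ol (geraniol)
Product: 21 (2E)-3,7-dimethylocta-2,6-dien-1-yl methyl carbonate
Conditions: ClCO2Me, pyridine, CH2Cl2, 0 °C
Reagents that add atoms: methyl chloroformate COC(=O)Cl
Why: Acylation of the primary allylic alcohol gives the ionisable carbonate.

Step 14
Reactants: 19 2-bromo-6-methyl-4-{[tri(propan-2-yl)silyl]oxy}phenol; 21 (2E)-3,7-dimethylocta-2,6-dien-1-yl methyl carbonate
Product: 22 2-bromo-1-{[(3S)-3,7-dimethylocta-1,6-dien-3-yl]oxy}-3-methyl-5-{[tri(propan-2-yl)silyl]oxy}benzene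
Conditions: Pd2(dba)3·CHCl3 (1 mol %), (S,S)-DACH-phenyl Trost ligand (3 mol %), CH2Cl2, 23 °C
Reagents that add atoms: none
Why: In this Tsuji–Trost asymmetric allylic O-alkylation zerovalent palladium ionises the carbonate to a π-geranyl complex and the phenol, deprotonated by the released methoxide, attacks the more substituted terminus inside the chiral pocket of the ligand, which sets the tertiary ether stereocentre.

Step 15
Reactants: 22 2-bromo-1-{[(3S)-3,7-dimethylocta-1,6-dien-3-yl]oxy}-3-methyl-5-{[tri(propan-2-yl)silyl]oxy}benzene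
Product: 24 {[(2S)-2,8-dimethyl-2-(4-methylpent-3-en-1-yl)-3,4-dihydro-2H-chromen-6-yl]oxy}tri(propan-2-yl)silane, via alkylborane 23 (not isolated)
Conditions: 9-BBN, THF, 0 → 23 °C; then Pd(dppf)Cl2 (5 mol %), K3PO4 (aq), DMF, 60 °C
Reagents that add atoms: none
Why: 9-BBN adds anti-Markovnikov to the monosubstituted vinyl group much faster than to the trisubstituted alkene, and the intramolecular B-alkyl Suzuki–Miyaura coupling with the ortho bromide closes the six-membered chroman ring without touching the C–O stereocentre.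

Step 16
Reactants: 24 {[(2S)-2,8-dimethyl-2-(4-methylpent-3-en-1-yl)-3,4-dihydro-2H-chromen-6-yl]oxy}tri(propan-2-yl)silane
Product: 25 (2E)-5-[(2S)-2,8-dimethyl-6-{[tri(propan-2-yl)silyl]oxy}-3,4-dihydro-2H-chromen-2-yl]-2-methylpent-2-en-1-ol
Conditions: SeO2 (0.3 equiv), t-BuOOH, salicylic acid (cat.), CH2Cl2, 23 °C
Reagents that add atoms: tert-butyl hydroperoxide CC(C)(C)OO
Why: Catalytic SeO2 allylic oxidation (ene reaction then [2,3]-shift) hydroxylates the (E)-methyl group of the trisubstituted alkene and should give the (E)-allylic alcohol.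

Step 17
Reactants: 25 (2E)-5-[(2S)-2,8-dimethyl-6-{[tri(propan-2-yl)silyl]oxy}-3,4-dihydro-2H-chromen-2-yl]-2-methylpent-2-en-1-ol
Product: 26 {[(2S)-2-[(3E)-5-bromo-4-methylpent-3-en-1-yl]-2,8-dimethyl-3,4-dihydro-2H-chromen-6-yl]oxy}tri(propan-2-yl)silane
Conditions: CBr4, PPh3, CH2Cl2, −20 °C
Reagents that add atoms: carbon tetrabromide BrC(Br)(Br)Br
Why: Appel bromination converts the primary allylic alcohol to the bromide by SN2 at low temperature with retention of the alkene geometry.

Step 18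
Reactants: 16 tert-butyl{[(1R,3R)-3-(iodomethyl)-2,2-dimethyl-4-methylidenecyclohexyl]oxy}dimethylsilane; 26 {[(2S)-2-[(3E)-5-bromo-4-methylpent-3-en-1-yl]-2,8-dimethyl-3,4-dihydro-2H-chromen-6-yl]oxy}tri(propan-2-yl)silane
Product: 29 tert-butyl{[(1R,3R)-3-{(3E)-6-[(2S)-2,8-dimethyl-6-{[tri(propan-2-yl)silyl]oxy}-3,4-dihydro-2H-chromen-2-yl]-3-methylhex-3-en-1-yl}-2,2-dimethyl-4-methylidenecyclohexyl]oxy}dimethylsilane, via alkyllithium 27 (not isolated), via alkylmagnesium bromide 28 (not isolated)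
Conditions: 16, t-BuLi (2.1 equiv), Et2O, −78 °C; MgBr2·OEt2; then 26, Li2CuCl4 (5 mol %), THF, −78 → 0 °C
Reagents that add atoms: none
Why: Iodine–lithium exchange and transmetalation give the Grignard reagent, which should couple with the primary allylic bromide under Li2CuCl4 catalysis (Kochi-type coupling) at the α-carbon with retention of the (E)-geometry.

Step 19
Reactants: 29 tert-butyl{[(1R,3R)-3-{(3E)-6-[(2S)-2,8-dimethyl-6-{[tri(propan-2-yl)silyl]oxy}-3,4-dihydro-2H-chromen-2-yl]-3-methylhex-3-en-1-yl}-2,2-dimethyl-4-methylidenecyclohexyl]oxy}dimethylsilane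
Product: 30 (2S)-2-{(3E)-6-[(1R,3R)-3-hydroxy-2,2-dimethyl-6-methylidenecyclohexyl]-4-methylhex-3-en-1-yl}-2,8-dimethyl-3,4-dihydro-2H-chromen-6-ol
Conditions: Bu4NF (5 equiv), THF, 23 → 50 °C
Reagents that add atoms: none
Why: Fluoride removes both the aryl triisopropylsilyl ether and the secondary tert-butyldimethylsilyl ether to release the target.

**Compound list**

1 | 3-methylbut-2-en-1-ol | CC(C)=CCO | starting material
2 | [(2S)-3,3-dimethyloxiran-2-yl]methanol | OC[C@@H]1OC1(C)C | intermediate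
3 | [(2S)-3,3-dimethyloxiran-2-yl]methyl 4-methylbenzenesulfonate | Cc1ccc(cc1)S(=O)(=O)OC[C@@H]1OC1(C)C | intermediate
4 | methyl 3-oxobutanoate | CC(=O)CC(=O)OC | starting material
5 | sodium lithium C2,C4-dianion of methyl 3-oxobutanoate | [CH2-]C(=O)[CH-]C(=O)OC.[Na+].[Li+] | intermediate
6 | methyl 5-[(2S)-3,3-dimethyloxiran-2-yl]-3-oxopentanoate | COC(=O)CC(=O)CC[C@@H]1OC1(C)C | intermediate
7 | methyl (3S)-3-hydroxy-2,2-dimethyl-6-oxocyclohexane-1-carboxylate (C1 epimers, interconverting) | O=C1CC[C@H](O)C(C)(C)C1C(=O)OC | intermediate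
8 | (1S,5S)-8,8-dimethyl-6-oxabicyclo[3.2.1]octane-2,7-dione | O=C1CC[C@H](O2)C(C)(C)[C@@H]1C2=O | intermediate
9 | (1R,5S)-8,8-dimethyl-2-methylidene-6-oxabicyclo[3.2.1]octan-7-one | C=C1CC[C@H](O2)C(C)(C)[C@@H]1C2=O | intermediate
10 | (1S,3R)-3-(hydroxymethyl)-2,2-dimethyl-4-methylidenecyclohexan-1-ol | C=C1CC[C@H](O)C(C)(C)[C@@H]1CO | intermediate
11 | (1S,3R)-3-({[tert-butyl(dimethyl)silyl]oxy}methyl)-2,2-dimethyl-4-methylidenecyclohexan-1-ol | C=C1CC[C@H](O)C(C)(C)[C@@H]1CO[Si](C)(C)C(C)(C)C | intermediate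
12 | (3R)-3-({[tert-butyl(dimethyl)silyl]oxy}methyl)-2,2-dimethyl-4-methylidenecyclohexan-1-one | C=C1CCC(=O)C(C)(C)[C@@H]1CO[Si](C)(C)C(C)(C)C | intermediate
13 | (3R)-3-(hydroxymethyl)-2,2-dimethyl-4-methylidenecyclohexan-1-one | C=C1CCC(=O)C(C)(C)[C@@H]1CO | intermediate
14 | (1R,3R)-3-(hydroxymethyl)-2,2-dimethyl-4-methylidenecyclohexan-1-ol | C=C1CC[C@@H](O)C(C)(C)[C@@H]1CO | intermediate
15 | (1R,3R)-3-(iodomethyl)-2,2-dimethyl-4-methylidenecyclohexan-1-ol | C=C1CC[C@@H](O)C(C)(C)[C@@H]1CI | intermediate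
16 | tert-butyl{[(1R,3R)-3-(iodomethyl)-2,2-dimethyl-4-methylidenecyclohexyl]oxy}dimethylsilane | C=C1CC[C@@H](O[Si](C)(C)C(C)(C)C)C(C)(C)[C@@H]1CI | intermediate
17 | 2-methylbenzene-1,4-diol | Cc1cc(O)ccc1O | starting material
18 | 2-methyl-4-{[tri(propan-2-yl)silyl]oxy}phenol | Cc1cc(O[Si](C(C)C)(C(C)C)C(C)C)ccc1O | intermediate
19 | 2-bromo-6-methyl-4-{[tri(propan-2-yl)silyl]oxy}phenol | Cc1cc(O[Si](C(C)C)(C(C)C)C(C)C)cc(Br)c1O | intermediate
20 | (2E)-3,7-dimethylocta-2,6-dien-1-ol (geraniol) | CC(C)=CCC/C(C)=C/CO | starting material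
21 | (2E)-3,7-dimethylocta-2,6-dien-1-yl methyl carbonate | CC(C)=CCC/C(C)=C/COC(=O)OC | intermediate
22 | 2-bromo-1-{[(3S)-3,7-dimethylocta-1,6-dien-3-yl]oxy}-3-methyl-5-{[tri(propan-2-yl)silyl]oxy}benzene | CC(C)=CCC[C@@](Oc1c(C)cc(O[Si](C(C)C)(C(C)C)C(C)C)cc1Br)(C)C=C | intermediate
23 | B-alkyl-9-borabicyclo[3.3.1]nonane adduct of 22 (boron on the terminal carbon of the former vinyl group) | CC(C)=CCC[C@@](Oc1c(C)cc(O[Si](C(C)C)(C(C)C)C(C)C)cc1Br)(C)CCB1C2CCCC1CCC2 | intermediate
24 | {[(2S)-2,8-dimethyl-2-(4-methylpent-3-en-1-yl)-3,4-dihydro-2H-chromen-6-yl]oxy}tri(propan-2-yl)silane | CC(C)=CCC[C@@]1(C)CCc2cc(O[Si](C(C)C)(C(C)C)C(C)C)cc(C)c2O1 | intermediate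
25 | (2E)-5-[(2S)-2,8-dimethyl-6-{[tri(propan-2-yl)silyl]oxy}-3,4-dihydro-2H-chromen-2-yl]-2-methylpent-2-en-1-ol | OC/C(C)=C/CC[C@@]1(C)CCc2cc(O[Si](C(C)C)(C(C)C)C(C)C)cc(C)c2O1 | intermediate
26 | {[(2S)-2-[(3E)-5-bromo-4-methylpent-3-en-1-yl]-2,8-dimethyl-3,4-dihydro-2H-chromen-6-yl]oxy}tri(propan-2-yl)silane | BrC/C(C)=C/CC[C@@]1(C)CCc2cc(O[Si](C(C)C)(C(C)C)C(C)C)cc(C)c2O1 | intermediate
27 | primary alkyllithium from 16 (lithium in place of iodine) | C=C1CC[C@@H](O[Si](C)(C)C(C)(C)C)C(C)(C)[C@@H]1C[Li] | intermediate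
28 | primary alkylmagnesium bromide from 27 | C=C1CC[C@@H](O[Si](C)(C)C(C)(C)C)C(C)(C)[C@@H]1C[Mg]Br | intermediate
29 | tert-butyl{[(1R,3R)-3-{(3E)-6-[(2S)-2,8-dimethyl-6-{[tri(propan-2-yl)silyl]oxy}-3,4-dihydro-2H-chromen-2-yl]-3-methylhex-3-en-1-yl}-2,2-dimethyl-4-methylidenecyclohexyl]oxy}dimethylsilane | C=C1CC[C@@H](O[Si](C)(C)C(C)(C)C)C(C)(C)[C@@H]1CC/C(C)=C/CC[C@@]1(C)CCc2cc(O[Si](C(C)C)(C(C)C)C(C)C)cc(C)c2O1 | intermediate
30 | (2S)-2-{(3E)-6-[(1R,3R)-3-hydroxy-2,2-dimethyl-6-methylidenecyclohexyl]-4-methylhex-3-en-1-yl}-2,8-dimethyl-3,4-dihydro-2H-chromen-6-ol | C=C1CC[C@@H](O)C(C)(C)[C@@H]1CC/C(C)=C/CC[C@@]1(C)CCc2cc(O)cc(C)c2O1 | target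

**Step count and risks**

Total steps: 19 (10 for the cyclohexane part, 7 for the chroman part, 2 after convergence). Longest linear sequence: 12 steps (steps 1–10, 18, 19).

Steps most likely to fail:

1. Step 2 (key step). The Lewis-acid stage may divert into O-alkylation by the enol oxygen or into a hydride shift of the opened epoxide to a ketone, and the lactone may fail to close in the same flask. Fallback, setting out from 3 and 4 and coming back at 9: the alkylation is quenched and epoxy keto ester 6 is isolated. NaH and ClP(O)(OEt)2 in Et2O give methyl (2Z)-3-[(diethoxyphosphoryl)oxy]-5-[(2S)-3,3-dimethyloxiran-2-yl]pent-2-enoate F1. (Me3SiCH2)2CuLi replaces the phosphate with retention to give methyl (2Z)-5-[(2S)-3,3-dimethyloxiran-2-yl]-3-[(trimethylsilyl)methyl]pent-2-enoate F2. BF3·OEt2 at −78 °C effects the epoxy–allylsilane cyclisation through a chair with the ester equatorial, giving methyl (1R,3S)-3-hydroxy-2,2-dimethyl-6-methylidenecyclohexane-1-carboxylate F3. TsOH in toluene then lactonises F3 to 9. This fallback forms the two ring bonds in separate steps.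

2. Step 8. Internal hydride delivery through the seven-membered arrangement may be slow, so that intermolecular reduction anti to the axial hydroxymethyl arm gives the cis-diol 10 again. Fallback, setting out from 11 and coming back at 14: the inversion is done by substitution. Mitsunobu reaction of 11 (4-nitrobenzoic acid, PPh3, DIAD, toluene) gives the inverted ester (1R,3R)-3-({[tert-butyl(dimethyl)silyl]oxy}methyl)-2,2-dimethyl-4-methylidenecyclohexyl 4-nitrobenzoate F4. K2CO3 in MeOH gives (1R,3R)-3-({[tert-butyl(dimethyl)silyl]oxy}methyl)-2,2-dimethyl-4-methylidenecyclohexan-1-ol F5, and Bu4NF gives 14.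

3. Step 14. The 2,6-disubstituted phenol may attack the less substituted allyl terminus or react with low enantioselectivity. Fallback, setting out from 18 and 21 and coming back at 24: the less hindered phenol 18 is coupled with 21 under the same catalyst to give 1-{[(3S)-3,7-dimethylocta-1,6-dien-3-yl]oxy}-2-methyl-4-{[tri(propan-2-yl)silyl]oxy}benzene F6. 9-BBN then NaOH/H2O2 gives (3S)-3,7-dimethyl-3-(2-methyl-4-{[tri(propan-2-yl)silyl]oxy}phenoxy)oct-6-en-1-ol F7, and Dess–Martin periodinane gives (3S)-3,7-dimethyl-3-(2-methyl-4-{[tri(propan-2-yl)silyl]oxy}phenoxy)oct-6-enal F8. BF3·OEt2 with Et3SiH at −78 °C closes the ring by intramolecular Friedel–Crafts hydroxyalkylation at the only free position ortho to the ether oxygen, with ionic reduction of the benzylic carbinol, to give 24.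

**Further compounds**

F1 | step 2 | methyl (2Z)-3-[(diethoxyphosphoryl)oxy]-5-[(2S)-3,3-dimethyloxiran-2-yl]pent-2-enoate | COC(=O)/C=C(\OP(=O)(OCC)OCC)CC[C@@H]1OC1(C)C
F2 | step 2 | methyl (2Z)-5-[(2S)-3,3-dimethyloxiran-2-yl]-3-[(trimethylsilyl)methyl]pent-2-enoate | COC(=O)/C=C(\C[Si](C)(C)C)CC[C@@H]1OC1(C)C
F3 | step 2 | methyl (1R,3S)-3-hydroxy-2,2-dimethyl-6-methylidenecyclohexane-1-carboxylate | C=C1CC[C@H](O)C(C)(C)[C@@H]1C(=O)OC
F4 | step 8 | (1R,3R)-3-({[tert-butyl(dimethyl)silyl]oxy}methyl)-2,2-dimethyl-4-methylidenecyclohexyl 4-nitrobenzoate | C=C1CC[C@@H](OC(=O)c2ccc(cc2)[N+](=O)[O-])C(C)(C)[C@@H]1CO[Si](C)(C)C(C)(C)C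
F5 | step 8 | (1R,3R)-3-({[tert-butyl(dimethyl)silyl]oxy}methyl)-2,2-dimethyl-4-methylidenecyclohexan-1-ol | C=C1CC[C@@H](O)C(C)(C)[C@@H]1CO[Si](C)(C)C(C)(C)C
F6 | step 14 | 1-{[(3S)-3,7-dimethylocta-1,6-dien-3-yl]oxy}-2-methyl-4-{[tri(propan-2-yl)silyl]oxy}benzene | CC(C)=CCC[C@@](Oc1ccc(O[Si](C(C)C)(C(C)C)C(C)C)cc1C)(C)C=C
F7 | step 14 | (3S)-3,7-dimethyl-3-(2-methyl-4-{[tri(propan-2-yl)silyl]oxy}phenoxy)oct-6-en-1-ol | CC(C)=CCC[C@@](Oc1ccc(O[Si](C(C)C)(C(C)C)C(C)C)cc1C)(C)CCO
F8 | step 14 | (3S)-3,7-dimethyl-3-(2-methyl-4-{[tri(propan-2-yl)silyl]oxy}phenoxy)oct-6-enal | CC(C)=CCC[C@@](Oc1ccc(O[Si](C(C)C)(C(C)C)C(C)C)cc1C)(C)CC=O
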